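**Strategy**

The dihydrofuran is disconnected at O1–C2 and C3a–C3 (benzofuran numbering). In ring A, C3a lies between the oxygen-bearing carbons C7a and C4, so ring A is carried as a 5-substituted cyclohexane-1,3-dione: C3a is then the only nucleophilic carbon and both oxygens are equivalent. Its phenyliodonium ylide, made in the flask, and benzyl-protected resveratrol are joined in a formal [3+2] annulation under a chiral dirhodium carboxylate, which forms both bonds and both stereocentres at once; the para-oxygenated aryl ring destined for C2 fixes the regiochemistry and the trans ring closure. Dehydrogenation of the cyclohexenone to the C4 phenol and hydrogenolysis of four benzyl ethers complete the synthesis.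

Key step: step 4

Remarks on the chemistry:
- 3-[4-(Benzyloxy)phenyl]propanal (1) is taken as a catalogue compound; otherwise it is one oxidation away from the commercial alcohol.
- Rh2(NTTL)4 is dirhodium tetrakis[N-(1,8-naphthaloyl)-tert-leucinate]. Which of its enantiomers delivers the 3S adduct is to be established on the first run.
- C6 of compounds 10–13 is a stereocentre of no consequence; both epimers are carried and converge in step 5.
- The target is (2S,3S), the trans isomer.

**Route**

Step 1
Reactants: 1 3-[4-(benzyloxy)phenyl]propanal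
Product: 2 (E)-6-[4-(benzyloxy)phenyl]hex-3-en-2-one
Conditions: Ph3P=CHC(O)CH3, toluene, 80 °C
Reagents that add atoms: 1-(triphenyl-λ5-phosphanylidene)propan-2-one, CC(=O)C=P(c1ccccc1)(c1ccccc1)c1ccccc1
Why: Wittig olefination with a carbonyl-stabilised ylide should give the E-enone selectively.

Step 2
Reactants: 2 (E)-6-[4-(benzyloxy)phenyl]hex-3-en-2-one
Product: 6 5-{2-[4-(benzyloxy)phenyl]ethyl}cyclohexane-1,3-dione, via Michael adduct 3 (not isolated), via keto ester 4 (not isolated), via keto acid 5 (not isolated)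
Conditions: CH2(CO2Me)2, NaOMe, MeOH, reflux; aq NaOH, reflux; aq HCl, 70 °C
Reagents that add atoms: dimethyl malonate, COC(=O)CC(=O)OC
Why: Michael addition of the malonate gives 3, Claisen ring closure of the methyl ketone onto an ester gives 4, and saponification to 5 followed by decarboxylation gives the dione (the classical synthesis of 5-substituted cyclohexane-1,3-diones); the benzyl aryl ether should tolerate the base and the brief warm dilute acid.

Step 3
Reactants: 7 (E)-5-[2-(4-hydroxyphenyl)ethenyl]benzene-1,3-diol (resveratrol)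
Product: 8 (E)-3,4',5-tris(benzyloxy)stilbene
Conditions: BnBr, K2CO3, DMF, 60 °C
Reagents that add atoms: benzyl bromide, BrCc1ccccc1
Why: Williamson etherification of all three phenols; the E-alkene is not touched.

Step 4
Reactants: 6 5-{2-[4-(benzyloxy)phenyl]ethyl}cyclohexane-1,3-dione; 8 (E)-3,4',5-tris(benzyloxy)stilbene
Product: 10 (2S,3S)-2-[4-(benzyloxy)phenyl]-3-[3,5-bis(benzyloxy)phenyl]-6-{2-[4-(benzyloxy)phenyl]ethyl}-2,3,6,7-tetrahydro-1-benzofuran-4(5H)-one, via iodonium ylide 9 (not isolated)
Conditions: PhI(OAc)2, MgO, Rh2(NTTL)4 (2 mol %, the enantiomer that leads to the 3S adduct), 4 Å molecular sieves, CH2Cl2, 0 → 25 °C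
Reagents that add atoms: none
Why: Proposed new method: dione 6 and PhI(OAc)2 give iodonium ylide 9, which passes its diacyl carbene to the dirhodium catalyst; the alkene of 8 attacks this electrophilic carbene with the carbon that carries the 3,5-bis(benzyloxy)phenyl ring, so that the charge develops on the carbon stabilised by the para-benzyloxyphenyl ring, and the enolate oxygen of the metal-bound dipole then closes onto that benzylic cation. The closest known reaction types are the dirhodium- or copper-catalysed formal [3+2] annulation of cyclic 2-diazo-1,3-diones and their phenyliodonium ylides with styrenes and enol ethers to 2,3-dihydrofurans, and the enantioselective alkene cyclopropanation by diacyl carbenes from phenyliodonium ylides of Meldrum's acid and malonates under chiral dirhodium tert-leucinate catalysts; asymmetric induction in the dihydrofuran manifold on a 1,2-diarylalkene has not been shown. The dihydrofuran ring is closed by attack of oxygen in a 5-exo-trig sense on the para-quinoid benzylic cation. C3 is set in the C–C bond formation by face selection on the alkene inside the chiral carboxylate pocket and, unlike the single benzylic centre of a terminal styrene adduct, cannot be lost in the dipole; C2 is set in the ring closure trans to the C3 aryl group by substrate control. The step needs regioselectivity, which the para-oxygen of the C2 aryl ring secures, chemoselectivity for the alkene over the alkoxyarenes, which the polarised stilbene double bond secures, and enantioselectivity, which rests on the catalyst alone and is the main risk.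

Step 5
Reactants: 10 (2S,3S)-2-[4-(benzyloxy)phenyl]-3-[3,5-bis(benzyloxy)phenyl]-6-{2-[4-(benzyloxy)phenyl]ethyl}-2,3,6,7-tetrahydro-1-benzofuran-4(5H)-one
Product: 14 (2S,3S)-2-[4-(benzyloxy)phenyl]-3-[3,5-bis(benzyloxy)phenyl]-6-{2-[4-(benzyloxy)phenyl]ethyl}-2,3-dihydro-1-benzofuran-4-ol, via selenide 11 (not isolated), via selenoxide 12 (not isolated), via dienone 13 (not isolated)
Conditions: LiN(i-Pr)2, THF, −78 °C; PhSeCl; then H2O2, pyridine, CH2Cl2, 0 → 25 °C
Reagents that add atoms: none
Why: Kinetic deprotonation of the vinylogous ester at C5 and selenenylation give 11, oxidation gives selenoxide 12, syn-elimination toward the only β-hydrogen (C6–H) gives cross-conjugated dienone 13, and this tautomerises to the phenol (α-selenenylation/selenoxide elimination); C2 and C3 are not involved and both C6 epimers converge.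

Step 6
Reactants: 14 (2S,3S)-2-[4-(benzyloxy)phenyl]-3-[3,5-bis(benzyloxy)phenyl]-6-{2-[4-(benzyloxy)phenyl]ethyl}-2,3-dihydro-1-benzofuran-4-ol
Product: 15 5-[(2S,3S)-4-hydroxy-2-(4-hydroxyphenyl)-6-[2-(4-hydroxyphenyl)ethyl]-2,3-dihydro-1-benzofuran-3-yl]benzene-1,3-diol
Conditions: H2 (1 atm), Pd/C, EtOAc–MeOH, 25 °C
Reagents that add atoms: none
Why: Hydrogenolysis of the four primary benzyl aryl ethers should be much faster than that of the hindered secondary C2–O1 bond of the ring, so the reaction is stopped once four equivalents of H2 are consumed; no stereocentre is touched.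

**Compound list**

1 | 3-[4-(benzyloxy)phenyl]propanal | O=CCCc1ccc(OCc2ccccc2)cc1 | starting material
2 | (E)-6-[4-(benzyloxy)phenyl]hex-3-en-2-one | CC(=O)/C=C/CCc1ccc(OCc2ccccc2)cc1 | intermediate
3 | dimethyl 2-{1-[4-(benzyloxy)phenyl]-5-oxohexan-3-yl}propanedioate | COC(=O)C(C(=O)OC)C(CCc1ccc(OCc2ccccc2)cc1)CC(C)=O | intermediate (not isolated)
4 | methyl 6-{2-[4-(benzyloxy)phenyl]ethyl}-2,4-dioxocyclohexane-1-carboxylate | COC(=O)C1C(=O)CC(=O)CC1CCc1ccc(OCc2ccccc2)cc1 | intermediate (not isolated)
5 | 6-{2-[4-(benzyloxy)phenyl]ethyl}-2,4-dioxocyclohexane-1-carboxylic acid | OC(=O)C1C(=O)CC(=O)CC1CCc1ccc(OCc2ccccc2)cc1 | intermediate (not isolated)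
6 | 5-{2-[4-(benzyloxy)phenyl]ethyl}cyclohexane-1,3-dione | O=C1CC(=O)CC(CCc2ccc(OCc3ccccc3)cc2)C1 | intermediate
7 | (E)-5-[2-(4-hydroxyphenyl)ethenyl]benzene-1,3-diol (resveratrol) | Oc1ccc(/C=C/c2cc(O)cc(O)c2)cc1 | starting material
8 | (E)-3,4',5-tris(benzyloxy)stilbene | C(Oc1ccc(/C=C/c2cc(OCc3ccccc3)cc(OCc3ccccc3)c2)cc1)c1ccccc1 | intermediate
9 | 5-{2-[4-(benzyloxy)phenyl]ethyl}-2-(phenyl-λ3-iodanylidene)cyclohexane-1,3-dione | O=C1CC(CCc2ccc(OCc3ccccc3)cc2)CC(=O)C1=Ic1ccccc1 | intermediate (not isolated)
10 | (2S,3S)-2-[4-(benzyloxy)phenyl]-3-[3,5-bis(benzyloxy)phenyl]-6-{2-[4-(benzyloxy)phenyl]ethyl}-2,3,6,7-tetrahydro-1-benzofuran-4(5H)-one (both C6 epimers) | c1ccccc1COc1ccc(CCC2CC(=O)C3=C(C2)O[C@H](c2ccc(OCc4ccccc4)cc2)[C@H]3c2cc(OCc4ccccc4)cc(OCc4ccccc4)c2)cc1 | intermediate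
11 | (2S,3S)-2-[4-(benzyloxy)phenyl]-3-[3,5-bis(benzyloxy)phenyl]-6-{2-[4-(benzyloxy)phenyl]ethyl}-5-(phenylselanyl)-2,3,6,7-tetrahydro-1-benzofuran-4(5H)-one | c1ccccc1COc1ccc(CCC2C([Se]c5ccccc5)C(=O)C3=C(C2)O[C@H](c2ccc(OCc4ccccc4)cc2)[C@H]3c2cc(OCc4ccccc4)cc(OCc4ccccc4)c2)cc1 | intermediate (not isolated)
12 | (2S,3S)-5-(benzeneseleninyl)-2-[4-(benzyloxy)phenyl]-3-[3,5-bis(benzyloxy)phenyl]-6-{2-[4-(benzyloxy)phenyl]ethyl}-2,3,6,7-tetrahydro-1-benzofuran-4(5H)-one | c1ccccc1COc1ccc(CCC2C([Se](=O)c5ccccc5)C(=O)C3=C(C2)O[C@H](c2ccc(OCc4ccccc4)cc2)[C@H]3c2cc(OCc4ccccc4)cc(OCc4ccccc4)c2)cc1 | intermediate (not isolated)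
13 | (2S,3S)-2-[4-(benzyloxy)phenyl]-3-[3,5-bis(benzyloxy)phenyl]-6-{2-[4-(benzyloxy)phenyl]ethyl}-2,3-dihydro-1-benzofuran-4(7H)-one | c1ccccc1COc1ccc(CCC2=CC(=O)C3=C(C2)O[C@H](c2ccc(OCc4ccccc4)cc2)[C@H]3c2cc(OCc4ccccc4)cc(OCc4ccccc4)c2)cc1 | intermediate (not isolated)
14 | (2S,3S)-2-[4-(benzyloxy)phenyl]-3-[3,5-bis(benzyloxy)phenyl]-6-{2-[4-(benzyloxy)phenyl]ethyl}-2,3-dihydro-1-benzofuran-4-ol | c1ccccc1COc1ccc(CCc2cc(O)c3c(c2)O[C@H](c2ccc(OCc4ccccc4)cc2)[C@H]3c2cc(OCc4ccccc4)cc(OCc4ccccc4)c2)cc1 | intermediate
15 | 5-[(2S,3S)-4-hydroxy-2-(4-hydroxyphenyl)-6-[2-(4-hydroxyphenyl)ethyl]-2,3-dihydro-1-benzofuran-3-yl]benzene-1,3-diol (CNP0315602.1) | Oc1ccc(CCc2cc(O)c3c(c2)O[C@H](c2ccc(O)cc2)[C@H]3c2cc(O)cc(O)c2)cc1 | target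

**Step count and risks**

Total step count: 6. Longest linear sequence: 5 steps (steps 1, 2, 4, 5, 6); step 3 is a one-step side branch.

Steps most likely to fail:

Step 4 (proposed new method). Facial selection in the carbene transfer may be poor, because the diacyl carbene is symmetric and the alkene approaches far from the chiral ligands. The transfer to a trans-1,2-disubstituted alkene may also be too slow, so that the ylide is lost by dimerisation or rearrangement. The fallback uses known chemistry and sets out from 6 and 8. Mn(OAc)3·2H2O in AcOH at 70 °C oxidises the dione to its α-radical, which adds to the same alkene carbon; oxidation of the benzylic radical and closure through oxygen should give the trans-dihydrofuran without absolute control. The product is 10 together with the (2R,3R)-enantiomer of 10 F1, each as both C6 epimers. Preparative chromatography on a chiral stationary phase (amylose tris(3,5-dimethylphenylcarbamate), supercritical CO2/MeOH) separates them, and the route is rejoined at 10.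

Step 5. The electrophilic selenium species or the peroxide may attack the electron-rich arenes and the newly formed resorcinol-type phenol, or the selenoxide may not eliminate cleanly. The fallback sets out from 10. LiN(SiMe3)2 and Me3SiCl in THF at −78 °C give (2S,3S)-2-[4-(benzyloxy)phenyl]-3-[3,5-bis(benzyloxy)phenyl]-6-{2-[4-(benzyloxy)phenyl]ethyl}-4-[(trimethylsilyl)oxy]-2,3,6,7-tetrahydro-1-benzofuran F2. Pd(OAc)2 in MeCN at 25 °C (Saegusa–Ito oxidation) then gives dienone 13, which tautomerises, and the route is rejoined at 14.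

Step 6. Over-reduction may occur: hydrogenolysis of the benzylic C2–O1 bond of the dihydrofuran once the para-phenol of the C2 aryl ring is free. The fallback sets out from 14 and removes the benzyl groups without hydrogen, by BCl3 and pentamethylbenzene in CH2Cl2 at −78 °C (Lewis-acid cleavage with a cation scavenger). It arrives directly at 15 and makes no new compound (F0).

**Further compounds**

F1 | step 4 | (2R,3R)-2-[4-(benzyloxy)phenyl]-3-[3,5-bis(benzyloxy)phenyl]-6-{2-[4-(benzyloxy)phenyl]ethyl}-2,3,6,7-tetrahydro-1-benzofuran-4(5H)-one | c1ccccc1COc1ccc(CCC2CC(=O)C3=C(C2)O[C@@H](c2ccc(OCc4ccccc4)cc2)[C@@H]3c2cc(OCc4ccccc4)cc(OCc4ccccc4)c2)cc1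
F2 | step 5 | (2S,3S)-2-[4-(benzyloxy)phenyl]-3-[3,5-bis(benzyloxy)phenyl]-6-{2-[4-(benzyloxy)phenyl]ethyl}-4-[(trimethylsilyl)oxy]-2,3,6,7-tetrahydro-1-benzofuran | c1ccccc1COc1ccc(CCC2C=C(O[Si](C)(C)C)C3=C(C2)O[C@H](c2ccc(OCc4ccccc4)cc2)[C@H]3c2cc(OCc4ccccc4)cc(OCc4ccccc4)c2)cc1
F0 | step 6 | none | none
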